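The route rests on opening ring C, the 1,3-dioxine that bridges the isochroman (rings A and B) and the isoquinoline, at two bonds: C3–C7′ and C1–O6′. Carbinol carbon C3 lies β to the acetyl ketone and C1 is an acetal carbon, so a 4-acetyl-1-methoxy-1H-isochromene offers both sites to an isoquinolin-6-ol that carries boron on C7′. In one operation a rhodium–diene catalyst adds the aryl group to C3 (setting C3, then C4 by protonation) and acid exchanges the C1 methoxy group for the phenol, closing ring C and fixing C1. Both partners descend from orcylaldehyde through one aryl iodide, whose iodine becomes a formyl group or the boron atom.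

Key step: step 11

Remarks on the chemistry
- Atom labels: isochroman numbering for rings A and B (C1 acetal carbon, O2, C3 carbinol carbon, C4 acetyl-bearing carbon, C5–C8 in ring A); isoquinoline atoms are primed. In these labels the target is (1R,3R,4S), with the C4 acetyl group cis to the C3–C7′ bond.
- Assumption: the (R,R) enantiomer of the diene ligand is written as the one that gives 3R. If a trial run shows the opposite sense, the (S,S) ligand is used and nothing else changes.
- The position between the methoxy and methoxymethoxy groups is lithiated once, in step 4, and trapped with iodine. Iodo imine 8 is the branch point. Iodine–magnesium exchange and formylation lead to ring A; lateral lithiation with the iodine kept leads to the boronic acid.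
- The tert-butyl imine made in step 5 serves both branches. It masks the aldehyde during the magnesium chemistry of step 6 and activates the neighbouring methyl group in steps 7 and 9.
- The C7 aldehyde is carried as a dimethyl acetal because it then forms in the same acidic methanol that closes ring B, so the two aldehydes of 14 need no separate protection.
- Iodine sits on the future C7′ before the isoquinoline is built, so the boron site does not depend on metalating the heterocycle.
- It is not certain that the cis acetyl group is the more stable C4 epimer of the bridged system, so no basic conditions are used from step 11 on.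

Step 1
Reactants: 1 2,4-dihydroxy-6-methylbenzaldehyde (orcylaldehyde)
Product: 2 2-hydroxy-4-(methoxymethoxy)-6-methylbenzaldehyde
Conditions: MOMCl (1.1 equiv), i-Pr2NEt, CH2Cl2, 0 °C → rt
Reagents that add atoms: chloromethyl methyl ether, COCCl
Why: The 2-hydroxyl is locked in a hydrogen bond to the aldehyde, so Williamson-type etherification takes the free, more acidic 4-hydroxyl.

Step 2
Reactants: 2 2-hydroxy-4-(methoxymethoxy)-6-methylbenzaldehyde
Product: 3 2-methoxy-4-(methoxymethoxy)-6-methylbenzaldehyde
Conditions: MeI, K2CO3, DMF, 40 °C
Reagents that add atoms: iodomethane, CI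
Why: Williamson methylation of the remaining chelated phenol, which carbonate in a dipolar solvent deprotonates well enough at 40 °C.

Step 3
Reactants: 3 2-methoxy-4-(methoxymethoxy)-6-methylbenzaldehyde
Product: 4 1-(dimethoxymethyl)-2-methoxy-4-(methoxymethoxy)-6-methylbenzene
Conditions: HC(OMe)3, MeOH, PPTS (5 mol %), rt
Reagents that add atoms: trimethyl orthoformate, COC(OC)OC
Why: Acid-catalysed acetalization driven by the orthoformate hides the aldehyde from butyllithium, and pyridinium tosylate at room temperature is too weak to cleave the aryl methoxymethyl ether.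

Step 4
Reactants: 4 1-(dimethoxymethyl)-2-methoxy-4-(methoxymethoxy)-6-methylbenzene
Product: 7 3-iodo-2-methoxy-4-(methoxymethoxy)-6-methylbenzaldehyde, via aryllithium 5 (not isolated), via iodo acetal 6 (not isolated)
Conditions: n-BuLi, THF, 0 °C; I2, −78 °C → rt; aq. Na2S2O3; then 1 M HCl, THF, 0 °C
Reagents that add atoms: iodine, II; water, O
Why: Directed ortho-metalation takes the one ring hydrogen flanked by the methoxy and methoxymethoxy groups, iodine traps the aryllithium, and the dilute acid of the work-up hydrolyses the electron-rich dimethyl acetal far faster than the methoxymethyl ether.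

Step 5
Reactants: 7 3-iodo-2-methoxy-4-(methoxymethoxy)-6-methylbenzaldehyde
Product: 8 (E)-N-tert-butyl-1-[3-iodo-2-methoxy-4-(methoxymethoxy)-6-methylphenyl]methanimine
Conditions: t-BuNH2 (3 equiv), 4 Å MS, CH2Cl2, rt
Reagents that add atoms: tert-butylamine, CC(C)(C)N
Why: Imine condensation gives a hindered aldimine that resists organomagnesium reagents, amide bases and carbanions and that acidifies the neighbouring methyl group for the later lateral lithiations.

Step 6
Reactants: 8 (E)-N-tert-butyl-1-[3-iodo-2-methoxy-4-(methoxymethoxy)-6-methylphenyl]methanimine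
Product: 11 1,1′-[2-methoxy-4-(methoxymethoxy)-6-methyl-1,3-phenylene]bis(N-tert-butylmethanimine) (both E), via arylmagnesium chloride 9 (not isolated), via formyl imine 10 (not isolated)
Conditions: iPrMgCl·LiCl (1.15 equiv), THF, −20 → 0 °C; DMF (3 equiv), 0 °C → rt; aq. NH4Cl; extract and evaporate; then t-BuNH2 (6 equiv), 4 Å MS, CH2Cl2, 40 °C
Reagents that add atoms: N,N-dimethylformamide, CN(C)C=O; tert-butylamine, CC(C)(C)N
Why: Iodine–magnesium exchange with the turbo-Grignard reagent is fast for an aryl iodide flanked by two chelating ether oxygens and leaves the hindered tert-butyl aldimine untouched, DMF formylates the arylmagnesium species (Bouveault aldehyde synthesis), and recondensation of the crude aldehyde with tert-butylamine gives the bis-imine and restores any imine lost in the aqueous quench.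

Step 7
Reactants: 11 1,1′-[2-methoxy-4-(methoxymethoxy)-6-methyl-1,3-phenylene]bis(N-tert-butylmethanimine)
Product: 14 2-methoxy-4-(methoxymethoxy)-6-(2-oxopropyl)benzene-1,3-dicarbaldehyde, via benzylic lithium species 12 (not isolated), via keto bis-imine 13 (not isolated)
Conditions: LDA (1.1 equiv), THF, −78 °C; MeC(O)N(OMe)Me, −78 → −20 °C; then 1 M HCl, THF, 0 °C → rt, extraction at pH 6–7
Reagents that add atoms: N-methoxy-N-methylacetamide, CC(=O)N(C)OC; water, O
Why: Lateral lithiation of an ortho-tolualdehyde tert-butylimine with LDA, which cannot metalate the ring, followed by Weinreb ketone synthesis, in which the ketone is released only on quench and so cannot protonate the anion, and dilute acid then returns both aldehydes.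

Step 8
Reactants: 14 2-methoxy-4-(methoxymethoxy)-6-(2-oxopropyl)benzene-1,3-dicarbaldehyde
Product: 16 1-[7-(dimethoxymethyl)-1,8-dimethoxy-6-(methoxymethoxy)-1H-isochromen-4-yl]ethan-1-one (the 4-acetyl-1-methoxy-1H-isochromene; racemic at C1), via enaminone 15 (not isolated)
Conditions: Me2NCH(OMe)2 (1.3 equiv), PhMe, 50 °C; evaporate; then (±)-CSA (1.3 equiv), HC(OMe)3, MeOH, 0 °C → rt; NaHCO3
Reagents that add atoms: N,N-dimethylformamide dimethyl acetal, COC(OC)N(C)C; methanol, CO; trimethyl orthoformate, COC(OC)OC
Why: Aminomethylenation with the amide acetal takes the benzylic methylene that the ketone and the diformyl arene activate, and in acidic methanol the oxygen of the adjacent C1 aldehyde adds to the aminomethylene carbon with loss of dimethylamine (6-endo addition–elimination, the enaminone route to chromones transposed) while C1 takes up methanol and the remote C7 aldehyde becomes its dimethyl acetal; C1 is formed racemic.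

Step 9
Reactants: 8 (E)-N-tert-butyl-1-[3-iodo-2-methoxy-4-(methoxymethoxy)-6-methylphenyl]methanimine
Product: 20 7-iodo-8-methoxy-3-methylisoquinolin-6-ol, via benzylic lithium species 17 (not isolated), via keto imine 18 (not isolated), via protected iodoisoquinoline 19 (not isolated)
Conditions: LDA (1.1 equiv), THF, −78 °C; MeC(O)N(OMe)Me, −78 → −20 °C; NH4OAc, AcOH–EtOH, 60 °C; then 3 M HCl, 50 °C; NaHCO3 to pH 7
Reagents that add atoms: N-methoxy-N-methylacetamide, CC(=O)N(C)OC; ammonium acetate, CC(=O)[O-].[NH4+]
Why: Lateral lithiation and Weinreb acylation as in step 7 (LDA does not exchange the aryl iodide, which has no ortho hydrogen for a halogen dance), condensation of the keto imine with ammonia to the isoquinoline with loss of tert-butylamine (the 1,5-dicarbonyl plus ammonia ring synthesis), and acid cleavage of the methoxymethyl ether, after which the amphoteric product should precipitate at pH 7.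

Step 10
Reactants: 20 7-iodo-8-methoxy-3-methylisoquinolin-6-ol
Product: 22 (6-hydroxy-8-methoxy-3-methylisoquinolin-7-yl)boronic acid, via magnesiated phenoxide 21 (not isolated)
Conditions: iPrMgCl·LiCl (2.1 equiv), THF, −30 → 0 °C; B(OMe)3, −30 °C → rt; aq. NH4Cl (pH 6–7)
Reagents that add atoms: trimethyl borate, COB(OC)OC; water, O
Why: The first equivalent of the turbo-Grignard reagent deprotonates the phenol and the second performs iodine–magnesium exchange, a protection-free magnesiation known for iodophenols and iodohydroxyquinolines in the presence of LiCl, and borate trapping with neutral hydrolysis gives the boronic acid without exposing it to strong acid or base.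

Step 11
Reactants: 16 1-[7-(dimethoxymethyl)-1,8-dimethoxy-6-(methoxymethoxy)-1H-isochromen-4-yl]ethan-1-one; 22 (6-hydroxy-8-methoxy-3-methylisoquinolin-7-yl)boronic acid
Product: 24 protected bicyclic acetal (1R,3R,4S)-4-acetyl-7-(dimethoxymethyl)-8-methoxy-6-(methoxymethoxy)isochroman bridged C1–O6′ and C3–C7′ to 8′-methoxy-3′-methylisoquinoline, via conjugate adduct 23 (not isolated)
Conditions: [RhCl(C2H4)2]2 (3 mol %), (R,R)-2,5-diphenylbicyclo[2.2.2]octa-2,5-diene ((R,R)-Ph-bod*, 6.6 mol %), KOH (6 mol %), 22 (1.8 equiv), dioxane–MeOH (10:1), 35 °C; evaporate; then (±)-CSA (3 equiv), 4 Å MS, CH2Cl2, 0 °C → rt; NaHCO3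
Reagents that add atoms: none
Why: Transmetalation of 22 to the hydroxo (methoxo) complex of monovalent rhodium gives an aryl–rhodium species that inserts the C3=C4 bond of 16 with the aryl group on C3, the β-carbon of the vinylogous ester, and methanol protonates the oxa-π-allyl rhodium at C4 on the face away from the new aryl group; this is the Hayashi–Miyaura 1,4-addition as known for chromones, and the anti protonation matches the kinetic cis products known from cyclic trisubstituted acceptors. Camphorsulfonic acid then ionizes the C1 methoxy acetal of 23 to a benzylic oxocarbenium ion (a 3,4-dihydroisochromenylium ion), and the C6′ phenol closes ring C by 6-endo-trig attack on C1. C3 is set by the chiral diene (enantioface of the enone), C4 by the anti protonation, which the base-poor medium should not undo, and C1 by the tether, because the phenol reaches the planar cation only from the face that carries C7′, so the racemic C1 of 16 is erased. The step needs C7′ and not the more nucleophilic C5′ to bond to C3, which the boron atom secures, and it needs insertion to outrun protodeboronation of the di-ortho-oxygenated boronic acid, for which the fast diene catalyst, 35 °C and a nearly neutral medium are chosen. Methanol as the proton source keeps both methyl acetals by degenerate exchange, and the catalyst has to override the C1 methoxy group in both enantiomers of 16.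

Step 12
Reactants: 24 protected bicyclic acetal
Product: 25 (1R,3R,4S)-4-acetyl-6-hydroxy-8-methoxyisochroman-7-carbaldehyde bridged C1–O6′ and C3–C7′ to 8′-methoxy-3′-methylisoquinoline (target, CNP0584953.1)
Conditions: 2 M HCl, THF, rt; NaHCO3 to pH 7
Reagents that add atoms: water, O
Why: Aqueous acid hydrolyses the dimethyl acetal and the methoxymethyl ether, while the bicyclic acetal can only reopen reversibly and the three stereocenters should persist, C4 because its enol would suffer allylic strain against C3–H and C5–H and so forms slowly.

Compound list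
1 | 2,4-dihydroxy-6-methylbenzaldehyde (orcylaldehyde) | Cc1cc(O)cc(O)c1C=O | starting material
2 | 2-hydroxy-4-(methoxymethoxy)-6-methylbenzaldehyde | Cc1cc(OCOC)cc(O)c1C=O | intermediate
3 | 2-methoxy-4-(methoxymethoxy)-6-methylbenzaldehyde | Cc1cc(OCOC)cc(OC)c1C=O | intermediate
4 | 1-(dimethoxymethyl)-2-methoxy-4-(methoxymethoxy)-6-methylbenzene | Cc1cc(OCOC)cc(OC)c1C(OC)OC | intermediate
5 | [3-(dimethoxymethyl)-2-methoxy-6-(methoxymethoxy)-4-methylphenyl]lithium | Cc1cc(OCOC)c([Li])c(OC)c1C(OC)OC | intermediate
6 | 1-(dimethoxymethyl)-3-iodo-2-methoxy-4-(methoxymethoxy)-6-methylbenzene | Cc1cc(OCOC)c(I)c(OC)c1C(OC)OC | intermediate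
7 | 3-iodo-2-methoxy-4-(methoxymethoxy)-6-methylbenzaldehyde | Cc1cc(OCOC)c(I)c(OC)c1C=O | intermediate
8 | (E)-N-tert-butyl-1-[3-iodo-2-methoxy-4-(methoxymethoxy)-6-methylphenyl]methanimine | Cc1cc(OCOC)c(I)c(OC)c1/C=N/C(C)(C)C | intermediate
9 | chloro{3-[(E)-(tert-butylimino)methyl]-2-methoxy-6-(methoxymethoxy)-4-methylphenyl}magnesium | Cc1cc(OCOC)c([Mg]Cl)c(OC)c1/C=N/C(C)(C)C | intermediate
10 | 3-[(E)-(tert-butylimino)methyl]-2-methoxy-6-(methoxymethoxy)-4-methylbenzaldehyde | Cc1cc(OCOC)c(C=O)c(OC)c1/C=N/C(C)(C)C | intermediate
11 | 1,1′-[2-methoxy-4-(methoxymethoxy)-6-methyl-1,3-phenylene]bis(N-tert-butylmethanimine), both E | Cc1cc(OCOC)c(/C=N/C(C)(C)C)c(OC)c1/C=N/C(C)(C)C | intermediate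
12 | benzylic lithium derivative of 11 (lithium on the former methyl carbon) | [Li]Cc1cc(OCOC)c(/C=N/C(C)(C)C)c(OC)c1/C=N/C(C)(C)C | intermediate
13 | 1-[2,4-bis[(E)-(tert-butylimino)methyl]-3-methoxy-5-(methoxymethoxy)phenyl]propan-2-one | CC(=O)Cc1cc(OCOC)c(/C=N/C(C)(C)C)c(OC)c1/C=N/C(C)(C)C | intermediate
14 | 2-methoxy-4-(methoxymethoxy)-6-(2-oxopropyl)benzene-1,3-dicarbaldehyde | CC(=O)Cc1cc(OCOC)c(C=O)c(OC)c1C=O | intermediate
15 | 6-[(E)-1-(dimethylamino)-3-oxobut-1-en-2-yl]-2-methoxy-4-(methoxymethoxy)benzene-1,3-dicarbaldehyde | CC(=O)/C(=C/N(C)C)c1cc(OCOC)c(C=O)c(OC)c1C=O | intermediate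
16 | 1-[7-(dimethoxymethyl)-1,8-dimethoxy-6-(methoxymethoxy)-1H-isochromen-4-yl]ethan-1-one, racemic at C1 | COc1c(C(OC)OC)c(OCOC)cc2c1C(OC)OC=C2C(C)=O | intermediate
17 | benzylic lithium derivative of 8 (lithium on the former methyl carbon) | [Li]Cc1cc(OCOC)c(I)c(OC)c1/C=N/C(C)(C)C | intermediate
18 | 1-[2-[(E)-(tert-butylimino)methyl]-4-iodo-3-methoxy-5-(methoxymethoxy)phenyl]propan-2-one | CC(=O)Cc1cc(OCOC)c(I)c(OC)c1/C=N/C(C)(C)C | intermediate
19 | 7-iodo-8-methoxy-6-(methoxymethoxy)-3-methylisoquinoline | COCOc1cc2cc(C)ncc2c(OC)c1I | intermediate
20 | 7-iodo-8-methoxy-3-methylisoquinolin-6-ol | Oc1cc2cc(C)ncc2c(OC)c1I | intermediate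
21 | chloromagnesium 7-(chloromagnesio)-8-methoxy-3-methylisoquinolin-6-olate | Cl[Mg]Oc1cc2cc(C)ncc2c(OC)c1[Mg]Cl | intermediate
22 | (6-hydroxy-8-methoxy-3-methylisoquinolin-7-yl)boronic acid | OB(O)c1c(O)cc2cc(C)ncc2c1OC | intermediate
23 | 1-[(3R,4S)-7-(dimethoxymethyl)-3-(6-hydroxy-8-methoxy-3-methylisoquinolin-7-yl)-1,8-dimethoxy-6-(methoxymethoxy)isochroman-4-yl]ethan-1-one, both C1 epimers | COc1c(C(OC)OC)c(OCOC)cc2c1C(OC)O[C@@H](c1c(O)cc3cc(C)ncc3c1OC)[C@H]2C(C)=O | intermediate
24 | (1R,3R,4S)-4-acetyl-7-(dimethoxymethyl)-8-methoxy-6-(methoxymethoxy)isochroman with C1 bonded to O6′ and C3 bonded to C7′ of 8′-methoxy-3′-methylisoquinoline (ring C: C1, O2, C3, C7′, C6′, O6′) | COc1c(C(OC)OC)c(OCOC)cc2c1[C@H]1Oc3cc4cc(C)ncc4c(OC)c3[C@H](O1)[C@H]2C(C)=O | intermediate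
25 | (1R,3R,4S)-4-acetyl-6-hydroxy-8-methoxyisochroman-7-carbaldehyde with C1 bonded to O6′ and C3 bonded to C7′ of 8′-methoxy-3′-methylisoquinoline (CNP0584953.1) | COc1c(C=O)c(O)cc2c1[C@H]1Oc3cc4cc(C)ncc4c(OC)c3[C@H](O1)[C@H]2C(C)=O | target

Total step count: 12.
Longest linear sequence: 10 steps (steps 1–8, 11, 12); the boronic acid branch (steps 1–5, 9, 10, 11, 12) has 9.

Steps most likely to fail

Step 11. Protodeboronation of the di-ortho-oxygenated boronic acid and binding of the isoquinoline nitrogen to rhodium may outpace insertion into the hindered, α-aryl-substituted vinylogous ester. The C1 methoxy group of racemic 16 may oppose the catalyst in one enantiomer and slow it or erode the enantiomeric purity at C3. Equilibration at C4 before the lock would give the C4 epimer. The fallback reverses the order of the two bond formations and makes the carbon–carbon bond within the molecule. It sets out from 16 and 20. Acid-catalysed exchange of the C1 methoxy group for the phenol of 20 ((±)-CSA, 4 Å MS, toluene, 40 °C, methanol removed) would give the mixed aryl acetal F1. Aryl radical cyclization ((Me3Si)3SiH, AIBN, toluene, 80 °C) would then close ring C by 6-exo attack of C7′ on C3, with the tether fixing C3 relative to C1, and hydrogen transfer to the C4 radical from the open convex face should give the cis acetyl group. The product is the racemic protected acetal F2, which is resolved on a chiral stationary phase; its (1R,3R,4S) enantiomer is 24, where the route resumes with step 12. Catalyst control of the absolute configuration is given up for a resolution.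

Step 8. Under the basic aminomethylenation conditions the free keto dialdehyde may cyclize by intramolecular aldol condensation to a naphthol. In acidic methanol the ketone oxygen may compete with the C1 aldehyde oxygen in the ring closure, methanol may add across the new C3=C4 bond, or the methoxymethyl ether may be lost. The fallback keeps the aldehydes masked during the condensation and closes the ring in water before any methanol is present. It sets out from 13, kept by quenching step 7 with aqueous NH4Cl instead of acid. DMF dimethyl acetal (toluene, 60 °C) would give the enaminone bis-imine F3. Aqueous acetic acid in THF would hydrolyse both imines and the enaminone, and the hydroxymethylene ketone would close onto the C1 aldehyde to the lactol F4. Trimethyl orthoformate and methanol with catalytic PPTS would then turn the lactol into the methyl acetal and the C7 aldehyde into its dimethyl acetal, which is 16.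

Step 10. Iodine–magnesium exchange on the electron-rich magnesium aryloxide may be sluggish, and the amphoteric, di-ortho-oxygenated boronic acid may lose boron or form anhydrides during isolation. The fallback forms the carbon–boron bond by palladium catalysis instead of through an organomagnesium species and gives a boronic ester that can be chromatographed. It sets out from 20: Miyaura borylation (Pd(OAc)2, SPhos, B2pin2, KOAc, dioxane, 80 °C) would give the pinacol boronate F5. F5 replaces 22 in step 11, where the ester transmetalates through the same rhodium methoxide, and the route is rejoined at 23.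

Further compounds
F1 | step 11 | 1-[7-(dimethoxymethyl)-1-[(7-iodo-8-methoxy-3-methylisoquinolin-6-yl)oxy]-8-methoxy-6-(methoxymethoxy)-1H-isochromen-4-yl]ethan-1-one (racemic) | COc1c(C(OC)OC)c(OCOC)cc2c1C(Oc1cc3cc(C)ncc3c(OC)c1I)OC=C2C(C)=O
F2 | step 11 | racemic protected bicyclic acetal (24 together with its enantiomer) | COc1c(C(OC)OC)c(OCOC)cc2c1[C@H]1Oc3cc4cc(C)ncc4c(OC)c3[C@H](O1)[C@H]2C(C)=O.COc1c(C(OC)OC)c(OCOC)cc2c1[C@@H]1Oc3cc4cc(C)ncc4c(OC)c3[C@@H](O1)[C@@H]2C(C)=O
F3 | step 8 | (E)-3-[2,4-bis[(E)-(tert-butylimino)methyl]-3-methoxy-5-(methoxymethoxy)phenyl]-4-(dimethylamino)but-3-en-2-one | CC(=O)/C(=C/N(C)C)c1cc(OCOC)c(/C=N/C(C)(C)C)c(OC)c1/C=N/C(C)(C)C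
F4 | step 8 | 4-acetyl-1-hydroxy-8-methoxy-6-(methoxymethoxy)-1H-isochromene-7-carbaldehyde (racemic lactol) | COc1c(C=O)c(OCOC)cc2c1C(O)OC=C2C(C)=O
F5 | step 10 | 8-methoxy-3-methyl-7-(4,4,5,5-tetramethyl-1,3,2-dioxaborolan-2-yl)isoquinolin-6-ol | COc1c(B2OC(C)(C)C(C)(C)O2)c(O)cc2cc(C)ncc12
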